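Each 5,6-dihydropyridin-2(1H)-one ring is grown on a carboxamide nitrogen instead of being coupled as a finished lactam. Everything rests on the N1–C6 bond of both lactam rings: bis(primary amide) 9 is N-acylated by 5-bromopentanoyl chloride, and each imide nitrogen so formed, acidic because it lies between the exocyclic cyclobutane carbonyl and ring carbonyl C2, displaces the terminal bromide and closes its six-membered ring. One operation forms four C–N bonds and both nitrogen rings; its ring-closing precursor, bis-imide 11 with two open 5-bromopentanoyl chains, arises in the same flask. The rings are carried saturated and desaturated at C3=C4 last. The all-trans cyclobutane core comes from amide-directed double C–H arylation and base epimerisation.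

Key step: step 5

Remark on the chemistry: the target is a meso compound, so its stereodescriptors fix only the relative configuration. Both aryl groups lie on one face of the cyclobutane, both acyl groups on the other, and every neighbouring pair is trans (written below as 1α,2β,3α,4β). Chiral compounds that occur only on fallback paths are racemic, and the selenium-bearing carbons of 13 and 14 form as inconsequential mixtures.

Step 1
Reactants: 1 cis-3-(methoxycarbonyl)cyclobutane-1-carboxylic acid; 2 8-aminoquinoline
Product: 3 methyl cis-3-(quinolin-8-ylcarbamoyl)cyclobutane-1-carboxylate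
Conditions: N,N'-diisopropylcarbodiimide, DMAP (cat.), CH2Cl2, 0 °C to rt
Reagents that add atoms: none
Why: Carbodiimide amide coupling (DMAP as acyl-transfer catalyst) joins the free acid to the weakly nucleophilic aromatic amine and installs the N,N-bidentate directing group; no stereocentre is formed and the cis-1,3 relationship of 1 is not touched.

Step 2
Reactants: 3 methyl cis-3-(quinolin-8-ylcarbamoyl)cyclobutane-1-carboxylate; 4 5-iodo-1,2,3-trimethoxybenzene (4 equiv)
Product: 5 methyl (1α,2α,3α,4α)-3-(quinolin-8-ylcarbamoyl)-2,4-bis(3,4,5-trimethoxyphenyl)cyclobutane-1-carboxylate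
Conditions: Pd(OAc)2 (10 mol %), AgOAc (3 equiv), PivOH (30 mol %), toluene, 110 °C
Reagents that add atoms: none
Why: Directed C–H arylation: the deprotonated quinolinyl amide binds divalent palladium through both nitrogens, the two methylene C–H bonds on the amide face are cleaved one after the other by concerted metalation–deprotonation in five-membered palladacycles, and oxidative addition of 4 to give tetravalent palladium, C–C reductive elimination and iodide removal by AgOAc place both aryl groups cis to the amide, which sets C2 and C4 and gives the all-cis ring.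

Step 3
Reactants: 5 methyl (1α,2α,3α,4α)-3-(quinolin-8-ylcarbamoyl)-2,4-bis(3,4,5-trimethoxyphenyl)cyclobutane-1-carboxylate
Product: 7 (1α,2β,3α,4β)-2,4-bis(3,4,5-trimethoxyphenyl)cyclobutane-1,3-dicarboxylic acid, via all-trans amido ester 6 (not isolated)
Conditions: NaOMe (2 equiv), MeOH, 65 °C; then NaOH, H2O, 130 °C (sealed tube); then aq. HCl
Reagents that add atoms: sodium hydroxide, [Na+].[OH-]
Why: Base epimerisation followed by ester and amide hydrolysis: methoxide reversibly removes the exposed hydrogens α to the two carbonyl groups, the strain of four cis substituents drives both carbonyl groups to the face opposite the aryl groups under thermodynamic control (this sets C1 and C3 and completes the all-trans array in 6), and hot hydroxide then cleaves the methyl ester and the quinolinyl amide.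

Step 4
Reactants: 7 (1α,2β,3α,4β)-2,4-bis(3,4,5-trimethoxyphenyl)cyclobutane-1,3-dicarboxylic acid
Product: 9 (1α,2β,3α,4β)-2,4-bis(3,4,5-trimethoxyphenyl)cyclobutane-1,3-dicarboxamide, via bis(acid chloride) 8 (not isolated)
Conditions: (COCl)2, DMF (cat.), CH2Cl2, 0 °C to rt; evaporate; NH3 (0.5 M in 1,4-dioxane), THF, 0 °C
Reagents that add atoms: ammonia, N
Why: Acid chloride formation with oxalyl chloride under DMF catalysis and ammonolysis is the standard way to a primary carboxamide; the α-centres are already in their thermodynamic trans positions, so transient enolisation of 8 cannot change the configuration.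

Step 5
Reactants: 9 (1α,2β,3α,4β)-2,4-bis(3,4,5-trimethoxyphenyl)cyclobutane-1,3-dicarboxamide; 10 5-bromopentanoyl chloride (2.1 equiv)
Product: 12 1,1'-[(1α,2β,3α,4β)-2,4-bis(3,4,5-trimethoxyphenyl)cyclobutane-1,3-dicarbonyl]bis(piperidin-2-one), via bis-imide 11 (not isolated)
Conditions: NaH (4.4 equiv), THF/DMF (4:1), 0 °C; 10, −20 °C to rt; then Bu4NI (cat.), 50 °C
Reagents that add atoms: none
Why: NaH converts each primary carboxamide of 9 into its sodium amidate, which is acylated at nitrogen by the acid chloride end of 10 to give bis-imide 11; the new imide N–H, flanked by the cyclobutane carbonyl and the pentanoyl carbonyl, is deprotonated by the second equivalent of NaH, and the imide nitrogen then displaces the primary bromide at the far end of its own chain in an intramolecular SN2 reaction that forms the N1–C6 bond and closes the piperidin-2-one ring. The closest known reaction type is the one-flask lactam synthesis from an N–H compound and an ω-haloacyl chloride (N-acylation followed by intramolecular N-alkylation, an intramolecular Gabriel-type imide alkylation). Each of the two rings closes in the 6-exo-tet mode, with nitrogen, C2 and the four methylene carbons in the ring and the leaving group outside it. No stereocentre is formed, and the four cyclobutane centres are not at risk because the all-trans array is the thermodynamic one. The step needs N- over O-alkylation of the ambident imide anion and mono- over diacylation at nitrogen: the soft primary bromide favours attack through nitrogen and Bu4NI returns any cyclic O-alkyl imidate to the lactam by reopening at C6, while the imide anion is a far poorer acyl acceptor than the amidate and is drained by the fast intramolecular alkylation.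

Step 6
Reactants: 12 1,1'-[(1α,2β,3α,4β)-2,4-bis(3,4,5-trimethoxyphenyl)cyclobutane-1,3-dicarbonyl]bis(piperidin-2-one)
Product: 15 1,1'-[(1α,2β,3α,4β)-2,4-bis(3,4,5-trimethoxyphenyl)cyclobutane-1,3-dicarbonyl]bis(5,6-dihydropyridin-2(1H)-one), via bis-selenide 13 (not isolated), via bis-selenoxide 14 (not isolated)
Conditions: LiN(SiMe3)2 (2.3 equiv), THF, −78 °C; PhSeBr (2.3 equiv), −78 °C; then H2O2 (30% aq.), pyridine, CH2Cl2, 0 °C to rt
Reagents that add atoms: none
Why: Enolate selenenylation and selenoxide syn-elimination: LiN(SiMe3)2 should remove a hydrogen from the unhindered ring methylene C3 of each N-acyl lactam in preference to the tertiary cyclobutane methine (flanked by two aryl-bearing carbons and leading to a strained exocyclic enolate), PhSeBr traps the enolates, and oxidation to the selenoxides triggers elimination towards C4, the only carbon with a syn β-hydrogen, so the double bond appears at C3=C4 of each ring without creating or disturbing a stereocentre.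

Compound list
1 | cis-3-(methoxycarbonyl)cyclobutane-1-carboxylic acid | COC(=O)[C@H]1C[C@@H](C(=O)O)C1 | starting material
2 | 8-aminoquinoline | Nc1cccc2cccnc12 | starting material
3 | methyl cis-3-(quinolin-8-ylcarbamoyl)cyclobutane-1-carboxylate | COC(=O)[C@H]1C[C@@H](C(=O)Nc2cccc3cccnc23)C1 | intermediate
4 | 5-iodo-1,2,3-trimethoxybenzene | COc1cc(I)cc(OC)c1OC | starting material
5 | methyl (1α,2α,3α,4α)-3-(quinolin-8-ylcarbamoyl)-2,4-bis(3,4,5-trimethoxyphenyl)cyclobutane-1-carboxylate (all four substituents cis) | COC(=O)[C@H]1[C@@H](c2cc(OC)c(OC)c(OC)c2)[C@@H](C(=O)Nc2cccc3cccnc23)[C@H]1c1cc(OC)c(OC)c(OC)c1 | intermediate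
6 | methyl (1α,2β,3α,4β)-3-(quinolin-8-ylcarbamoyl)-2,4-bis(3,4,5-trimethoxyphenyl)cyclobutane-1-carboxylate (all-trans amido ester) | COc1cc([C@H]2[C@H](C(=O)OC)[C@@H](c3cc(OC)c(OC)c(OC)c3)[C@@H]2C(=O)Nc2cccc3cccnc23)cc(OC)c1OC | intermediate
7 | (1α,2β,3α,4β)-2,4-bis(3,4,5-trimethoxyphenyl)cyclobutane-1,3-dicarboxylic acid | COc1cc([C@H]2[C@H](C(=O)O)[C@@H](c3cc(OC)c(OC)c(OC)c3)[C@@H]2C(=O)O)cc(OC)c1OC | intermediate
8 | (1α,2β,3α,4β)-2,4-bis(3,4,5-trimethoxyphenyl)cyclobutane-1,3-dicarbonyl dichloride | COc1cc([C@H]2[C@H](C(=O)Cl)[C@@H](c3cc(OC)c(OC)c(OC)c3)[C@@H]2C(=O)Cl)cc(OC)c1OC | intermediate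
9 | (1α,2β,3α,4β)-2,4-bis(3,4,5-trimethoxyphenyl)cyclobutane-1,3-dicarboxamide | COc1cc([C@H]2[C@H](C(N)=O)[C@@H](c3cc(OC)c(OC)c(OC)c3)[C@@H]2C(N)=O)cc(OC)c1OC | intermediate
10 | 5-bromopentanoyl chloride | O=C(Cl)CCCCBr | starting material
11 | (1α,2β,3α,4β)-N1,N3-bis(5-bromopentanoyl)-2,4-bis(3,4,5-trimethoxyphenyl)cyclobutane-1,3-dicarboxamide (bis-imide) | COc1cc([C@H]2[C@H](C(=O)NC(=O)CCCCBr)[C@@H](c3cc(OC)c(OC)c(OC)c3)[C@@H]2C(=O)NC(=O)CCCCBr)cc(OC)c1OC | intermediate
12 | 1,1'-[(1α,2β,3α,4β)-2,4-bis(3,4,5-trimethoxyphenyl)cyclobutane-1,3-dicarbonyl]bis(piperidin-2-one) | COc1cc([C@H]2[C@H](C(=O)N3CCCCC3=O)[C@@H](c3cc(OC)c(OC)c(OC)c3)[C@@H]2C(=O)N2CCCCC2=O)cc(OC)c1OC | intermediate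
13 | 1,1'-[(1α,2β,3α,4β)-2,4-bis(3,4,5-trimethoxyphenyl)cyclobutane-1,3-dicarbonyl]bis[3-(phenylselanyl)piperidin-2-one] (bis-selenide) | COc1cc([C@H]2[C@H](C(=O)N3CCCC([Se]c4ccccc4)C3=O)[C@@H](c3cc(OC)c(OC)c(OC)c3)[C@@H]2C(=O)N2CCCC([Se]c3ccccc3)C2=O)cc(OC)c1OC | intermediate
14 | 1,1'-[(1α,2β,3α,4β)-2,4-bis(3,4,5-trimethoxyphenyl)cyclobutane-1,3-dicarbonyl]bis[3-(phenylseleninyl)piperidin-2-one] (bis-selenoxide) | COc1cc([C@H]2[C@H](C(=O)N3CCCC([Se](=O)c4ccccc4)C3=O)[C@@H](c3cc(OC)c(OC)c(OC)c3)[C@@H]2C(=O)N2CCCC([Se](=O)c3ccccc3)C2=O)cc(OC)c1OC | intermediate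
15 | 1,1'-[(1α,2β,3α,4β)-2,4-bis(3,4,5-trimethoxyphenyl)cyclobutane-1,3-dicarbonyl]bis(5,6-dihydropyridin-2(1H)-one) | COc1cc([C@H]2[C@H](C(=O)N3CCC=CC3=O)[C@@H](c3cc(OC)c(OC)c(OC)c3)[C@@H]2C(=O)N2CCC=CC2=O)cc(OC)c1OC | target

Total step count: 6. Longest linear sequence: 6 steps (1 to 15).

Steps most likely to fail

Step 2. The second cyclopalladation may stall on the crowded all-cis face, or the amide-bearing carbon may epimerise between the two arylations and steer the second aryl group to the wrong face. The fallback sets out from 3 and comes back at 7 by a stepwise arylation–epimerisation–arylation sequence. Mono-arylation of 3 with a slight excess of 4 (Pd(OAc)2, AgOAc, toluene, 80 °C) should give racemic methyl (1α,2α,3α)-3-(quinolin-8-ylcarbamoyl)-2-(3,4,5-trimethoxyphenyl)cyclobutane-1-carboxylate F1. Brief exposure to NaOMe in MeOH at rt, under which the ester-bearing carbon equilibrates much faster than the amide-bearing one, should move only the ester to the other face and give racemic methyl (1β,2α,3α)-3-(quinolin-8-ylcarbamoyl)-2-(3,4,5-trimethoxyphenyl)cyclobutane-1-carboxylate F2. A second arylation with 4, again cis to the amide but now on a less crowded ring, should give methyl (1β,2α,3α,4α)-3-(quinolin-8-ylcarbamoyl)-2,4-bis(3,4,5-trimethoxyphenyl)cyclobutane-1-carboxylate F3. Under the conditions of step 3, F3 should be inverted at the amide-bearing carbon and cleaved to 7.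

Step 6. Enolisation may occur at the cyclobutane methine instead of the lactam methylene, one carbon may be selenenylated twice, or the lactam enolate may transfer the exocyclic acyl group from nitrogen to carbon. The fallback sets out from 9 and comes back at 15; it carries the C3=C4 double bond, as a Z-alkene, into the same N1–C6 ring closure, so no enolate chemistry is needed afterwards. Commercial 4-chlorobut-1-yne is deprotonated (n-BuLi, THF, −78 °C) and carboxylated with CO2 to 5-chloropent-2-ynoic acid F4. Semihydrogenation (H2, Pd/CaCO3 poisoned with Pb(OAc)2, quinoline, EtOAc) should give (2Z)-5-chloropent-2-enoic acid F5. Neutral activation with 1-chloro-N,N,2-trimethylprop-1-en-1-amine in CH2Cl2 at 0 °C should give (2Z)-5-chloropent-2-enoyl chloride F6 without Z-to-E isomerisation. Acylation of the sodium bis-amidate of 9 (NaH, THF, −40 °C) with F6 should give (1α,2β,3α,4β)-N1,N3-bis[(2Z)-5-chloropent-2-enoyl]-2,4-bis(3,4,5-trimethoxyphenyl)cyclobutane-1,3-dicarboxamide F7. Its Z geometry lets each imide nitrogen reach C6, so Cs2CO3 and NaI (cat.) in DMF at 40 °C should close both rings and give 15 directly.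

Step 3. The hindered quinolinyl amide may be cleaved incompletely, or the ester or amide may be hydrolysed before its α-carbon has inverted, which leaves a cis carboxylate that no longer epimerises. The fallback sets out from 5 and comes back at 7; it activates the amide so that inversion and cleavage both occur under mild alkoxide conditions. Boc2O and DMAP in MeCN should give methyl (1α,2α,3α,4α)-3-[(tert-butoxycarbonyl)(quinolin-8-yl)carbamoyl]-2,4-bis(3,4,5-trimethoxyphenyl)cyclobutane-1-carboxylate F8. Both of its α-hydrogens are now ester-like in acidity, so NaOMe in MeOH at 65 °C should epimerise both centres and methanolyse the twisted amide to dimethyl (1α,2β,3α,4β)-2,4-bis(3,4,5-trimethoxyphenyl)cyclobutane-1,3-dicarboxylate F9. Saponification with LiOH in THF/H2O then gives 7.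

Further compounds
F1 | step 2 | racemic methyl (1α,2α,3α)-3-(quinolin-8-ylcarbamoyl)-2-(3,4,5-trimethoxyphenyl)cyclobutane-1-carboxylate | COC(=O)[C@H]1[C@@H](c2cc(OC)c(OC)c(OC)c2)[C@@H](C(=O)Nc2cccc3cccnc23)C1
F2 | step 2 | racemic methyl (1β,2α,3α)-3-(quinolin-8-ylcarbamoyl)-2-(3,4,5-trimethoxyphenyl)cyclobutane-1-carboxylate | COC(=O)[C@@H]1[C@@H](c2cc(OC)c(OC)c(OC)c2)[C@@H](C(=O)Nc2cccc3cccnc23)C1
F3 | step 2 | methyl (1β,2α,3α,4α)-3-(quinolin-8-ylcarbamoyl)-2,4-bis(3,4,5-trimethoxyphenyl)cyclobutane-1-carboxylate | COC(=O)[C@@H]1[C@@H](c2cc(OC)c(OC)c(OC)c2)[C@@H](C(=O)Nc2cccc3cccnc23)[C@H]1c1cc(OC)c(OC)c(OC)c1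
F4 | step 6 | 5-chloropent-2-ynoic acid | OC(=O)C#CCCCl
F5 | step 6 | (2Z)-5-chloropent-2-enoic acid | OC(=O)/C=C\CCCl
F6 | step 6 | (2Z)-5-chloropent-2-enoyl chloride | ClC(=O)/C=C\CCCl
F7 | step 6 | (1α,2β,3α,4β)-N1,N3-bis[(2Z)-5-chloropent-2-enoyl]-2,4-bis(3,4,5-trimethoxyphenyl)cyclobutane-1,3-dicarboxamide | COc1cc([C@H]2[C@H](C(=O)NC(=O)/C=C\CCCl)[C@@H](c3cc(OC)c(OC)c(OC)c3)[C@@H]2C(=O)NC(=O)/C=C\CCCl)cc(OC)c1OC
F8 | step 3 | methyl (1α,2α,3α,4α)-3-[(tert-butoxycarbonyl)(quinolin-8-yl)carbamoyl]-2,4-bis(3,4,5-trimethoxyphenyl)cyclobutane-1-carboxylate | COC(=O)[C@H]1[C@@H](c2cc(OC)c(OC)c(OC)c2)[C@@H](C(=O)N(C(=O)OC(C)(C)C)c2cccc3cccnc23)[C@H]1c1cc(OC)c(OC)c(OC)c1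
F9 | step 3 | dimethyl (1α,2β,3α,4β)-2,4-bis(3,4,5-trimethoxyphenyl)cyclobutane-1,3-dicarboxylate | COc1cc([C@H]2[C@H](C(=O)OC)[C@@H](c3cc(OC)c(OC)c(OC)c3)[C@@H]2C(=O)OC)cc(OC)c1OC
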